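**Retrosynthetic overview**
1. Target 11 ⇐ 10 (MOM removal) ⇐ 7 by a late para-Claisen–Cope shift: the 2'-O-prenyl group that protects ring B is relayed O → C3' → C5' and becomes the C-prenyl group.
2. 7 ⇐ 2 + 5: the C3–C1' bond is made by direct C3–H zincation of the chromone and Negishi coupling. No 3-halochromone, arylboron reagent, deoxybenzoin or pre-prenylated ring B is used.
3. 2 ⇐ 7-hydroxychromone 1 (MOM ether); 5 ⇐ 2-bromo-5-methoxyphenol 3 + prenyl bromide 4.
4. Ring order: no ring is built. The benzopyranone (rings A and C) and ring B are bought intact, then joined and decorated.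

Assumption: the target has no stereocentre and no stereogenic double bond, so the "single enantiomer" is the achiral compound itself; 1, 3, 4 and TMPZnCl·LiCl (THF solution) are taken as commercial.

**Step 1**
Reactants: 1 7-hydroxychromen-4-one
Product: 2 7-(methoxymethoxy)chromen-4-one
Conditions: MOMCl (1.3 equiv), K2CO3 (2 equiv), acetone, 0 °C to rt
Reagents that add atoms: chloromethyl methyl ether (MOMCl), COCCl
Why: Williamson-type O-alkylation of the acidic 7-OH by the reactive α-chloro ether gives the MOM acetal, which removes the only acidic proton before the amide base of step 3.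

**Step 2**
Reactants: 3 2-bromo-5-methoxyphenol; 4 prenyl bromide (1-bromo-3-methylbut-2-ene)
Product: 5 1-bromo-4-methoxy-2-(3-methylbut-2-enyloxy)benzene
Conditions: K2CO3, acetone, reflux
Reagents that add atoms: none
Why: Williamson ether synthesis (SN2 at the primary allylic bromide) on the phenoxide; O-alkylation dominates in acetone and the aryl bromide is inert.

**Step 3**
Reactants: 2 7-(methoxymethoxy)chromen-4-one; 5 1-bromo-4-methoxy-2-(3-methylbut-2-enyloxy)benzene
Product: 7 7-(methoxymethoxy)-3-[4-methoxy-2-(3-methylbut-2-enyloxy)phenyl]chromen-4-one, via C3-zincated chromone 6 (not isolated)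
Conditions: 2 (1.2 equiv), TMPZnCl·LiCl (1.3 equiv), THF, −30 to 25 °C, 1 h; then 5 (1.0 equiv), Pd(OAc)2 (2 mol %), SPhos (4 mol %), 50 °C
Reagents that add atoms: TMPZnCl·LiCl (2,2,6,6-tetramethylpiperidin-1-ylzinc chloride lithium chloride), CC1(C)CCCC(C)(C)N1[Zn]Cl.[Li+].[Cl-]; it supplies the Zn and Cl of 6 and leaves no atom in 7
Why: Carbonyl-directed C–H zincation followed by Negishi cross-coupling: the hindered zinc amide bound at the chromone carbonyl removes the neighbouring C3–H (no MgCl2 or BF3·OEt2 is added, since carbonyl-bound Lewis acids steer metalation to C2), the covalent C–Zn bond does not expel the ring oxygen, and zerovalent palladium with SPhos couples 6 to the hindered, electron-rich bromide 5 faster than the aryl–palladium species can add to the trisubstituted prenyl alkene.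

**Step 4**
Reactants: 7 7-(methoxymethoxy)-3-[4-methoxy-2-(3-methylbut-2-enyloxy)phenyl]chromen-4-one
Product: 10 3-[2-hydroxy-4-methoxy-5-(3-methylbut-2-enyl)phenyl]-7-(methoxymethoxy)chromen-4-one, via ortho-dienone 8 (not isolated), via para-dienone 9 (not isolated)
Conditions: N,N-diethylaniline, 200 °C, sealed tube, argon
Reagents that add atoms: none
Why: Tandem aromatic Claisen and Cope rearrangement (para-Claisen): a [3,3] shift of the prenyl ether to C3' (the other ortho carbon, C1', is blocked) gives dienone 8, whose crowded reverse-prenylated carbon between two oxygen-bearing carbons passes the allyl unit on by a second [3,3] shift to C5' (para to the oxygen), and enolisation of 9 gives the phenol with a normal prenyl group; it is a pure isomerisation, and the transient sp3 centres of 8 and 9 are racemic and vanish on aromatisation.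

**Step 5**
Reactants: 10 3-[2-hydroxy-4-methoxy-5-(3-methylbut-2-enyl)phenyl]-7-(methoxymethoxy)chromen-4-one
Product: 11 7-hydroxy-3-[2-hydroxy-4-methoxy-5-(3-methylbut-2-enyl)phenyl]chromen-4-one
Conditions: HCl (about 1 M in MeOH), 40 °C
Reagents that add atoms: none
Why: Acid-catalysed acetal solvolysis (MOM cleavage by transacetalisation to methanol); the prenyl group has OMe and H as ortho neighbours, so chroman formation is impossible and brief dilute acid leaves the alkene and the chromone untouched.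

**Compound list**
1 | 7-hydroxychromen-4-one (7-hydroxychromone) | Oc1ccc2c(=O)ccoc2c1 | starting material
2 | 7-(methoxymethoxy)chromen-4-one | COCOc1ccc2c(=O)ccoc2c1 | intermediate
3 | 2-bromo-5-methoxyphenol | COc1ccc(Br)c(O)c1 | starting material
4 | prenyl bromide (1-bromo-3-methylbut-2-ene) | CC(C)=CCBr | starting material
5 | 1-bromo-4-methoxy-2-(3-methylbut-2-enyloxy)benzene | COc1ccc(Br)c(OCC=C(C)C)c1 | intermediate
6 | 3-(chlorozincio)-7-(methoxymethoxy)chromen-4-one (C3-zincated chromone, LiCl complex, not isolated) | COCOc1ccc2c(=O)c([Zn]Cl)coc2c1 | intermediate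
7 | 7-(methoxymethoxy)-3-[4-methoxy-2-(3-methylbut-2-enyloxy)phenyl]chromen-4-one | COCOc1ccc2c(=O)c(-c3ccc(OC)cc3OCC=C(C)C)coc2c1 | intermediate
8 | ortho-dienone: 3-[4-methoxy-5-(2-methylbut-3-en-2-yl)-6-oxocyclohexa-1,3-dien-1-yl]-7-(methoxymethoxy)chromen-4-one (racemic, not isolated) | COCOc1ccc2c(=O)c(C3=CC=C(OC)C(C(C)(C)C=C)C3=O)coc2c1 | intermediate
9 | para-dienone: 3-[4-methoxy-3-(3-methylbut-2-enyl)-6-oxocyclohexa-1,4-dien-1-yl]-7-(methoxymethoxy)chromen-4-one (racemic, not isolated) | COCOc1ccc2c(=O)c(C3=CC(CC=C(C)C)C(OC)=CC3=O)coc2c1 | intermediate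
10 | 3-[2-hydroxy-4-methoxy-5-(3-methylbut-2-enyl)phenyl]-7-(methoxymethoxy)chromen-4-one | COCOc1ccc2c(=O)c(-c3cc(CC=C(C)C)c(OC)cc3O)coc2c1 | intermediate
11 | 7-hydroxy-3-[2-hydroxy-4-methoxy-5-(3-methylbut-2-enyl)phenyl]chromen-4-one (achiral) | COc1cc(O)c(-c2coc3cc(O)ccc3c2=O)cc1CC=C(C)C | target

**Totals**
Total steps: 5. Longest linear sequence: 4 (steps 1, 3, 4, 5 or steps 2, 3, 4, 5).

**Steps most likely to fail**

Step 4 is the main risk. Dienone 8 may enolise before the Cope shift and give the 3'-(2-methylbut-3-en-2-yl) isomer, or the ether may lose isoprene. The fallback sets out from 3 and comes back at 11; it brings the prenyl group in by cross-coupling instead of by rearrangement. Phenol 3 is protected with MOMCl and K2CO3 as 1-bromo-4-methoxy-2-(methoxymethoxy)benzene F5. F5 is coupled with zinc reagent 6 (made from 2 as in step 3) under Pd(OAc)2 and SPhos to give 7-(methoxymethoxy)-3-[4-methoxy-2-(methoxymethoxy)phenyl]chromen-4-one F6. NBS in MeCN at 0 °C brominates the most activated open position of ring B, para to the 2'-oxygen, to give 3-[5-bromo-4-methoxy-2-(methoxymethoxy)phenyl]-7-(methoxymethoxy)chromen-4-one F7. Stille coupling with tributyl(3-methylbut-2-enyl)stannane and Pd(PPh3)4 in DMF at 90 °C gives 7-(methoxymethoxy)-3-[4-methoxy-2-(methoxymethoxy)-5-(3-methylbut-2-enyl)phenyl]chromen-4-one F8. HCl in MeOH then removes both MOM groups and gives 11.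

Step 3 is the second risk. The zinc amide may attack C2 instead of C3, the metalated chromone may ring-open, or the aryl–palladium intermediate from 5 may cyclise onto the prenyl alkene. The fallback sets out from 2 and 5 and comes back at 7; it reverses the polarity of the coupling. Pyrrolidine in MeOH opens 2 to the enaminone (E)-1-[2-hydroxy-4-(methoxymethoxy)phenyl]-3-(pyrrolidin-1-yl)prop-2-en-1-one F1. I2 in CHCl3 recloses F1 with iodination, strictly at C3, to 3-iodo-7-(methoxymethoxy)chromen-4-one F2. Bromide 5 is exchanged with n-BuLi in THF at −78 °C to [4-methoxy-2-(3-methylbut-2-enyloxy)phenyl]lithium F3, and ZnCl2 converts F3 into [4-methoxy-2-(3-methylbut-2-enyloxy)phenyl]zinc chloride F4. Negishi coupling of F2 with F4 (Pd(PPh3)4, THF, 40 °C) gives 7; here palladium inserts on the chromone, so it never sits next to the prenyl ether.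

Step 5 is the third risk. Methanolic HCl may add across the prenyl double bond before the MOM group is gone. The fallback sets out from 1 and comes back at 11; it replaces the acid-labile group by a base-labile ester. Compound 1 is acylated with pivaloyl chloride and K2CO3 in acetone to 4-oxochromen-7-yl 2,2-dimethylpropanoate F9. TMPZnCl·LiCl, which tolerates esters, gives 3-(chlorozincio)-4-oxochromen-7-yl 2,2-dimethylpropanoate F10, and coupling with 5 as in step 3 gives 3-[4-methoxy-2-(3-methylbut-2-enyloxy)phenyl]-4-oxochromen-7-yl 2,2-dimethylpropanoate F11. Heating as in step 4 passes through the ortho-dienone 3-[4-methoxy-5-(2-methylbut-3-en-2-yl)-6-oxocyclohexa-1,3-dien-1-yl]-4-oxochromen-7-yl 2,2-dimethylpropanoate F12 and the para-dienone 3-[4-methoxy-3-(3-methylbut-2-enyl)-6-oxocyclohexa-1,4-dien-1-yl]-4-oxochromen-7-yl 2,2-dimethylpropanoate F13 to 3-[2-hydroxy-4-methoxy-5-(3-methylbut-2-enyl)phenyl]-4-oxochromen-7-yl 2,2-dimethylpropanoate F14. K2CO3 in MeOH at rt then cleaves the ester and gives 11 without any acid.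

**Further compounds**
F1 | step 3 | (E)-1-[2-hydroxy-4-(methoxymethoxy)phenyl]-3-(pyrrolidin-1-yl)prop-2-en-1-one | COCOc1ccc(C(=O)/C=C/N2CCCC2)c(O)c1
F2 | step 3 | 3-iodo-7-(methoxymethoxy)chromen-4-one | COCOc1ccc2c(=O)c(I)coc2c1
F3 | step 3 | [4-methoxy-2-(3-methylbut-2-enyloxy)phenyl]lithium | [Li]c1ccc(OC)cc1OCC=C(C)C
F4 | step 3 | [4-methoxy-2-(3-methylbut-2-enyloxy)phenyl]zinc chloride | Cl[Zn]c1ccc(OC)cc1OCC=C(C)C
F5 | step 4 | 1-bromo-4-methoxy-2-(methoxymethoxy)benzene | COCOc1cc(OC)ccc1Br
F6 | step 4 | 7-(methoxymethoxy)-3-[4-methoxy-2-(methoxymethoxy)phenyl]chromen-4-one | COCOc1ccc2c(=O)c(-c3ccc(OC)cc3OCOC)coc2c1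
F7 | step 4 | 3-[5-bromo-4-methoxy-2-(methoxymethoxy)phenyl]-7-(methoxymethoxy)chromen-4-one | COCOc1ccc2c(=O)c(-c3cc(Br)c(OC)cc3OCOC)coc2c1
F8 | step 4 | 7-(methoxymethoxy)-3-[4-methoxy-2-(methoxymethoxy)-5-(3-methylbut-2-enyl)phenyl]chromen-4-one | COCOc1ccc2c(=O)c(-c3cc(CC=C(C)C)c(OC)cc3OCOC)coc2c1
F9 | step 5 | 4-oxochromen-7-yl 2,2-dimethylpropanoate | CC(C)(C)C(=O)Oc1ccc2c(=O)ccoc2c1
F10 | step 5 | 3-(chlorozincio)-4-oxochromen-7-yl 2,2-dimethylpropanoate | CC(C)(C)C(=O)Oc1ccc2c(=O)c([Zn]Cl)coc2c1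
F11 | step 5 | 3-[4-methoxy-2-(3-methylbut-2-enyloxy)phenyl]-4-oxochromen-7-yl 2,2-dimethylpropanoate | CC(C)(C)C(=O)Oc1ccc2c(=O)c(-c3ccc(OC)cc3OCC=C(C)C)coc2c1
F12 | step 5 | 3-[4-methoxy-5-(2-methylbut-3-en-2-yl)-6-oxocyclohexa-1,3-dien-1-yl]-4-oxochromen-7-yl 2,2-dimethylpropanoate (racemic) | CC(C)(C)C(=O)Oc1ccc2c(=O)c(C3=CC=C(OC)C(C(C)(C)C=C)C3=O)coc2c1
F13 | step 5 | 3-[4-methoxy-3-(3-methylbut-2-enyl)-6-oxocyclohexa-1,4-dien-1-yl]-4-oxochromen-7-yl 2,2-dimethylpropanoate (racemic) | CC(C)(C)C(=O)Oc1ccc2c(=O)c(C3=CC(CC=C(C)C)C(OC)=CC3=O)coc2c1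
F14 | step 5 | 3-[2-hydroxy-4-methoxy-5-(3-methylbut-2-enyl)phenyl]-4-oxochromen-7-yl 2,2-dimethylpropanoate | CC(C)(C)C(=O)Oc1ccc2c(=O)c(-c3cc(CC=C(C)C)c(OC)cc3O)coc2c1
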